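Ring A carries the CH2CH2 bridge at C1, OH at C3, OMe at C5 and 4-hydroxybenzyl groups at C2 and C6; ring B carries the bridge at C1', OH at C3' and the third 4-hydroxybenzyl group at C5'.
Feature used: the arms on C2, C6 and C5' all end in the same para-hydroxyphenyl ring (rings C, D, E), whose ipso carbon sits on a carbon that can be a carbonyl, so each ring maps onto an aryl ethynyl ketone plus a 1-methoxy-3-siloxybutadiene.
Cuts: the three benzylic CH2 groups go back to diaryl ketones; rings C, D and E are each cut at the C-ipso–C-ortho and C-ortho'–C-meta' bonds; the ynones go back through aldehydes to aryl bromides at C2, C6 and C5'; the bibenzyl is cut at the CH2–C1' bond.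
Forward: rings A and B are bought and joined by hydroboration/B-alkyl Suzuki–Miyaura coupling, then brominated, formylated, ethynylated and oxidised; rings C, D and E are then built together in one threefold cycloaddition–aromatisation; carbonyl reduction and hydrogenolysis finish.
Stereochemistry: the target has no stereocentre; the carbinol and CH(OMe) centres met on the way form as mixtures and are all destroyed.
Key step: step 9

Remark: compounds 12, 15 and 17 arise as diastereomer mixtures at centres that later steps remove, so they are carried on as mixtures and written without stereodescriptors.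

Step 1
Reactants: 1 3-hydroxy-5-methoxybenzaldehyde
Product: 2 3-(benzyloxy)-5-methoxybenzaldehyde
Conditions: BnBr, K2CO3, DMF, rt
Reagents that add atoms: benzyl bromide, BrCc1ccccc1
Why: Williamson ether synthesis, in which the phenoxide formed with K2CO3 is alkylated by benzyl bromide while the aldehyde is inert; benzyl is chosen because it should survive organolithium, Grignard, oxidation and cycloaddition conditions and leave by hydrogenolysis at the end.

Step 2
Reactants: 2 3-(benzyloxy)-5-methoxybenzaldehyde
Product: 3 1-(benzyloxy)-3-methoxy-5-vinylbenzene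
Conditions: Ph3PCH3Br, KOt-Bu, THF, 0 °C → rt
Reagents that add atoms: methyltriphenylphosphonium bromide, C[P+](c1ccccc1)(c1ccccc1)c1ccccc1.[Br-]
Why: Wittig methylenation, in which the non-stabilised ylide made in the flask converts the aromatic aldehyde into the styrene through an oxaphosphetane and leaves the benzyl and methyl ethers untouched.

Step 3
Reactants: 4 3-bromo-5-iodophenol
Product: 5 1-(benzyloxy)-3-bromo-5-iodobenzene
Conditions: BnBr, K2CO3, DMF, rt
Reagents that add atoms: benzyl bromide, BrCc1ccccc1
Why: Williamson ether synthesis on the only acidic group; the aryl iodide and aryl bromide do not react with K2CO3 or benzyl bromide.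

Step 4
Reactants: 3 1-(benzyloxy)-3-methoxy-5-vinylbenzene; 5 1-(benzyloxy)-3-bromo-5-iodobenzene
Product: 7 1-(benzyloxy)-3-[2-(3-(benzyloxy)-5-bromophenyl)ethyl]-5-methoxybenzene, via B-alkyl-9-BBN borane 6 (not isolated)
Conditions: 9-BBN, THF, 0 °C → rt; then 5, PdCl2(dppf) (5 mol %), 3 M aq. NaOH, THF, rt → 40 °C
Reagents that add atoms: none
Why: Anti-Markovnikov hydroboration of the styrene with 9-BBN places boron on the terminal carbon, and the B-alkyl Suzuki–Miyaura coupling then forms the CH2–C1' bond, because zerovalent palladium inserts into the C–I bond of 5 far faster than into its C–Br bond near room temperature, so the ring B bromide is kept for step 6.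

Step 5
Reactants: 7 1-(benzyloxy)-3-[2-(3-(benzyloxy)-5-bromophenyl)ethyl]-5-methoxybenzene
Product: 8 1-(benzyloxy)-2,4-dibromo-3-[2-(3-(benzyloxy)-5-bromophenyl)ethyl]-5-methoxybenzene (Br at C2 and C6 of ring A and at C5' of ring B)
Conditions: NBS (2.05 equiv), MeCN, 0 °C → rt, dark
Reagents that add atoms: N-bromosuccinimide, O=C1CCC(=O)N1Br
Why: Electrophilic aromatic bromination, in which C2 and C6 of ring A are each ortho to one alkoxy group and para to the other (the usual halogenation sites of 5-alkylresorcinol diethers), C4 between the two alkoxy groups is the crowded site that reacts last, and ring B with one alkoxy group and a deactivating bromine is much less reactive, so two equivalents should stop at the tribromide.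

Step 6
Reactants: 8 1-(benzyloxy)-2,4-dibromo-3-[2-(3-(benzyloxy)-5-bromophenyl)ethyl]-5-methoxybenzene
Product: 10 4-(benzyloxy)-2-[2-(3-(benzyloxy)-5-formylphenyl)ethyl]-6-methoxybenzene-1,3-dicarbaldehyde, via trilithio bibenzyl 9 (not isolated)
Conditions: t-BuLi (6.2 equiv), THF, −78 °C; DMF, −78 → 0 °C; H2O
Reagents that add atoms: N,N-dimethylformamide, CN(C)C=O
Why: Threefold bromine–lithium exchange, made irreversible by two equivalents of t-BuLi per bromide and helped on ring A by the ortho alkoxy groups, followed by formylation of each aryllithium with DMF and hydrolysis of the hemiaminal salts; ortho-lithiated aryl benzyl ethers are stable at −78 °C.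

Step 7
Reactants: 10 4-(benzyloxy)-2-[2-(3-(benzyloxy)-5-formylphenyl)ethyl]-6-methoxybenzene-1,3-dicarbaldehyde; 11 ethynylmagnesium bromide
Product: 12 1,1'-{4-(benzyloxy)-2-[2-(3-(benzyloxy)-5-(1-hydroxyprop-2-yn-1-yl)phenyl)ethyl]-6-methoxy-1,3-phenylene}bis(prop-2-yn-1-ol) (diastereomer mixture)
Conditions: HC≡CMgBr (4.5 equiv), THF, −20 → 0 °C; aq. NH4Cl
Reagents that add atoms: ethynylmagnesium bromide 11, C#C[Mg]Br
Why: Grignard 1,2-addition of a small sp nucleophile to the three aromatic aldehydes, including the two di-ortho-substituted ones on ring A; the three carbinol centres form without control, which does not matter because step 8 removes them.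

Step 8
Reactants: 12 1,1'-{4-(benzyloxy)-2-[2-(3-(benzyloxy)-5-(1-hydroxyprop-2-yn-1-yl)phenyl)ethyl]-6-methoxy-1,3-phenylene}bis(prop-2-yn-1-ol)
Product: 13 1,1'-{4-(benzyloxy)-2-[2-(3-(benzyloxy)-5-propynoylphenyl)ethyl]-6-methoxy-1,3-phenylene}bis(prop-2-yn-1-one) (propynoyl groups at C2, C6 and C5')
Conditions: activated MnO2 (excess), CH2Cl2, rt
Reagents that add atoms: none
Why: MnO2 oxidation of alcohols that are both benzylic and propargylic to aryl ethynyl ketones under neutral conditions; the filtration work-up keeps the Michael-sensitive terminal ynones away from nucleophiles, and benzyl ethers and terminal alkynes are inert.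

Step 9
Reactants: 13 1,1'-{4-(benzyloxy)-2-[2-(3-(benzyloxy)-5-propynoylphenyl)ethyl]-6-methoxy-1,3-phenylene}bis(prop-2-yn-1-one); 14 trans-1-methoxy-3-trimethylsiloxy-1,3-butadiene
Product: 16 {4-(benzyloxy)-2-[2-(3-(benzyloxy)-5-(4-hydroxybenzoyl)phenyl)ethyl]-6-methoxy-1,3-phenylene}bis[(4-hydroxyphenyl)methanone], via threefold cyclohexadiene cycloadduct 15 (not isolated)
Conditions: 14 (6 equiv), toluene, 90 °C; then 1 M HCl, THF, rt
Reagents that add atoms: trans-1-methoxy-3-trimethylsiloxy-1,3-butadiene 14, CO/C=C/C(=C)O[Si](C)(C)C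
Why: The electron-poor C≡C of each propynoyl group reacts with the electron-rich diene in a normal-electron-demand, asynchronous [4+2] cycloaddition in which the diene CH2 terminus (C4) adds to the terminal alkyne carbon and the CH(OMe) terminus (C1) to the alkyne carbon bearing the acyl group, giving a 1,4-cyclohexadiene on each arm. Acid then hydrolyses the silyl enol ether and eliminates methanol, so each adduct aromatises to a 4-hydroxyphenyl ketone with its oxygen para to the carbonyl carbon, the future benzylic CH2. The closest known reaction type is the Diels–Alder/aromatisation of 1-methoxy-3-siloxybutadienes with acetylenic ketones and esters to para-hydroxyaryl carbonyl compounds, here run three times on one substrate. Rings C, D and E each close by an intermolecular [4+2] cycloaddition that forms the C-ipso–C-ortho and C-ortho'–C-meta' bonds in one event, followed by aromatisation, and no ring is closed through a tether. The CH(OMe) centres of 15 form without control and vanish on aromatisation, so no stereocentre has to be set. The step needs para regiochemistry and complete threefold conversion: the first comes from pairing the most nucleophilic diene carbon (C4, raised by the 3-siloxy group) with the beta carbon of each ynone, the second from three ynones that are not conjugated with one another and each offer an unhindered terminal CH for the first bond, supported by excess diene.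

Step 10
Reactants: 16 {4-(benzyloxy)-2-[2-(3-(benzyloxy)-5-(4-hydroxybenzoyl)phenyl)ethyl]-6-methoxy-1,3-phenylene}bis[(4-hydroxyphenyl)methanone]
Product: 17 {4-(benzyloxy)-2-[2-(3-(benzyloxy)-5-[hydroxy(4-hydroxyphenyl)methyl]phenyl)ethyl]-6-methoxy-1,3-phenylene}bis[(4-hydroxyphenyl)methanol] (diastereomer mixture)
Conditions: NaBH4 (excess), THF/MeOH, 0 → 50 °C; aq. NH4Cl
Reagents that add atoms: none
Why: Borohydride reduction of diaryl ketones to benzhydrols, run with excess reagent and gentle warming because the ring A carbonyls are flanked by two ortho substituents; benzyl ethers are inert, the three new carbinol centres form without control and are removed in step 11, and any arm reduced further to CH2 through its quinone methide converges on the same final product.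

Step 11
Reactants: 17 {4-(benzyloxy)-2-[2-(3-(benzyloxy)-5-[hydroxy(4-hydroxyphenyl)methyl]phenyl)ethyl]-6-methoxy-1,3-phenylene}bis[(4-hydroxyphenyl)methanol]
Product: 18 2,4-bis(4-hydroxybenzyl)-3-{2-[3-hydroxy-5-(4-hydroxybenzyl)phenyl]ethyl}-5-methoxyphenol (CNP0204120.0)
Conditions: H2 (1 atm), 10% Pd/C, EtOAc/AcOH, rt
Reagents that add atoms: none
Why: Catalytic hydrogenolysis over palladium should cleave the two aryl benzyl ethers and the three benzhydrylic C–O bonds, which are doubly benzylic and para to a phenol and so ionise under mild acid to quinone methides that are hydrogenated at once; the arenes, the methyl ether and the bridge are not reduced at 1 atm.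

Compound list
1 | 3-hydroxy-5-methoxybenzaldehyde | COc1cc(O)cc(C=O)c1 | starting material
2 | 3-(benzyloxy)-5-methoxybenzaldehyde | COc1cc(OCc2ccccc2)cc(C=O)c1 | intermediate
3 | 1-(benzyloxy)-3-methoxy-5-vinylbenzene | C=Cc1cc(OC)cc(OCc2ccccc2)c1 | intermediate
4 | 3-bromo-5-iodophenol | Oc1cc(Br)cc(I)c1 | starting material
5 | 1-(benzyloxy)-3-bromo-5-iodobenzene | Brc1cc(I)cc(OCc2ccccc2)c1 | intermediate
6 | 9-[2-(3-(benzyloxy)-5-methoxyphenyl)ethyl]-9-borabicyclo[3.3.1]nonane (not isolated) | COc1cc(OCc2ccccc2)cc(CCB2C3CCCC2CCC3)c1 | intermediate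
7 | 1-(benzyloxy)-3-[2-(3-(benzyloxy)-5-bromophenyl)ethyl]-5-methoxybenzene | COc1cc(OCc2ccccc2)cc(CCc2cc(OCc3ccccc3)cc(Br)c2)c1 | intermediate
8 | 1-(benzyloxy)-2,4-dibromo-3-[2-(3-(benzyloxy)-5-bromophenyl)ethyl]-5-methoxybenzene | COc1cc(OCc2ccccc2)c(Br)c(CCc2cc(OCc3ccccc3)cc(Br)c2)c1Br | intermediate
9 | trilithio bibenzyl, Li in place of each Br of 8 (not isolated) | COc1cc(OCc2ccccc2)c([Li])c(CCc2cc(OCc3ccccc3)cc([Li])c2)c1[Li] | intermediate
10 | 4-(benzyloxy)-2-[2-(3-(benzyloxy)-5-formylphenyl)ethyl]-6-methoxybenzene-1,3-dicarbaldehyde | COc1cc(OCc2ccccc2)c(C=O)c(CCc2cc(OCc3ccccc3)cc(C=O)c2)c1C=O | intermediate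
11 | ethynylmagnesium bromide | C#C[Mg]Br | starting material
12 | 1,1'-{4-(benzyloxy)-2-[2-(3-(benzyloxy)-5-(1-hydroxyprop-2-yn-1-yl)phenyl)ethyl]-6-methoxy-1,3-phenylene}bis(prop-2-yn-1-ol), diastereomer mixture | COc1cc(OCc2ccccc2)c(C(O)C#C)c(CCc2cc(OCc3ccccc3)cc(C(O)C#C)c2)c1C(O)C#C | intermediate
13 | 1,1'-{4-(benzyloxy)-2-[2-(3-(benzyloxy)-5-propynoylphenyl)ethyl]-6-methoxy-1,3-phenylene}bis(prop-2-yn-1-one) | COc1cc(OCc2ccccc2)c(C(=O)C#C)c(CCc2cc(OCc3ccccc3)cc(C(=O)C#C)c2)c1C(=O)C#C | intermediate
14 | trans-1-methoxy-3-trimethylsiloxy-1,3-butadiene | CO/C=C/C(=C)O[Si](C)(C)C | starting material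
15 | threefold cycloadduct, each acyl group carrying a 6-methoxy-4-(trimethylsiloxy)cyclohexa-1,4-dien-1-yl ring, diastereomer mixture (not isolated) | COc1cc(OCc2ccccc2)c(C(=O)C2=CCC(O[Si](C)(C)C)=CC2OC)c(CCc2cc(OCc3ccccc3)cc(C(=O)C3=CCC(O[Si](C)(C)C)=CC3OC)c2)c1C(=O)C1=CCC(O[Si](C)(C)C)=CC1OC | intermediate
16 | {4-(benzyloxy)-2-[2-(3-(benzyloxy)-5-(4-hydroxybenzoyl)phenyl)ethyl]-6-methoxy-1,3-phenylene}bis[(4-hydroxyphenyl)methanone] | COc1cc(OCc2ccccc2)c(C(=O)c2ccc(O)cc2)c(CCc2cc(OCc3ccccc3)cc(C(=O)c3ccc(O)cc3)c2)c1C(=O)c1ccc(O)cc1 | intermediate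
17 | {4-(benzyloxy)-2-[2-(3-(benzyloxy)-5-[hydroxy(4-hydroxyphenyl)methyl]phenyl)ethyl]-6-methoxy-1,3-phenylene}bis[(4-hydroxyphenyl)methanol], diastereomer mixture | COc1cc(OCc2ccccc2)c(C(O)c2ccc(O)cc2)c(CCc2cc(OCc3ccccc3)cc(C(O)c3ccc(O)cc3)c2)c1C(O)c1ccc(O)cc1 | intermediate
18 | 2,4-bis(4-hydroxybenzyl)-3-{2-[3-hydroxy-5-(4-hydroxybenzyl)phenyl]ethyl}-5-methoxyphenol | COc1cc(O)c(Cc2ccc(O)cc2)c(CCc2cc(O)cc(Cc3ccc(O)cc3)c2)c1Cc1ccc(O)cc1 | target

Total step count: 11.
Longest linear sequence: 10 steps (steps 1, 2 and 4 to 11); the ring B branch is step 3 and joins at step 4.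

Steps most likely to fail

Step 9. The two ring A ynones, each flanked by two ortho substituents, may react more slowly than the ring B ynone, while the terminal ynones oligomerise by conjugate addition at the temperature needed; the result would be mixtures of mono-, bis- and tris-adducts. The fallback gives up the ring construction and brings rings C, D and E in as preformed aryl nucleophiles. It sets out from trialdehyde 10: threefold addition of 4-(benzyloxy)phenylmagnesium bromide (THF, 0 °C) should give the tris(diarylcarbinol) pentabenzyl ether F2. Hydrogenolysis of F2 under the conditions of step 11 should cleave the three benzhydrylic C–O bonds and all five benzyl ethers and return to the route at target 18.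

Step 6. Exchange at the second ring A bromide may stay incomplete, a lithio centre may be protonated before formylation, or t-BuLi may deprotonate a benzyl ether CH2; each would give under-formylated mixtures. The fallback avoids organolithiums and sets out from tribromide 8. Threefold Suzuki–Miyaura vinylation with potassium vinyltrifluoroborate (Pd(OAc)2, SPhos, K2CO3, toluene/H2O, 90 °C) should give the tris(vinyl) bibenzyl F1. Lemieux–Johnson cleavage of F1 (K2OsO4·2H2O cat., NaIO4, 2,6-lutidine, dioxane/H2O) should then return to the route at trialdehyde 10.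

Step 10. Hydride delivery to the two ring A carbonyls may be slow, because the twisted, di-ortho-substituted ring A shields both faces and phenoxide formation under the basic conditions lowers the electrophilicity, so reduction may stop partway. The fallback works under acid, where the phenols stay neutral and the carbonyls are activated by protonation. It sets out from tris-ketone 16: ionic hydrogenation with Et3SiH and CF3CO2H (CH2Cl2, 0 °C → rt) should give the tris(4-hydroxybenzyl) bis(benzyl ether) F3 directly. Hydrogenolysis of F3 (H2, 10% Pd/C, EtOAc) should return to the route at target 18.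

Further compounds
F1 | step 6 | 1-(benzyloxy)-3-[2-(3-(benzyloxy)-5-vinylphenyl)ethyl]-5-methoxy-2,4-divinylbenzene | COc1cc(OCc2ccccc2)c(C=C)c(CCc2cc(OCc3ccccc3)cc(C=C)c2)c1C=C
F2 | step 9 | {4-(benzyloxy)-2-[2-(3-(benzyloxy)-5-[(4-(benzyloxy)phenyl)(hydroxy)methyl]phenyl)ethyl]-6-methoxy-1,3-phenylene}bis[(4-(benzyloxy)phenyl)methanol] | COc1cc(OCc2ccccc2)c(C(O)c2ccc(OCc3ccccc3)cc2)c(CCc2cc(OCc3ccccc3)cc(C(O)c3ccc(OCc4ccccc4)cc3)c2)c1C(O)c1ccc(OCc2ccccc2)cc1
F3 | step 10 | 4,4'-{[4-(benzyloxy)-2-[2-(3-(benzyloxy)-5-(4-hydroxybenzyl)phenyl)ethyl]-6-methoxy-1,3-phenylene]bis(methylene)}diphenol | COc1cc(OCc2ccccc2)c(Cc2ccc(O)cc2)c(CCc2cc(OCc3ccccc3)cc(Cc3ccc(O)cc3)c2)c1Cc1ccc(O)cc1
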